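You read the flask at 2.5 min, and since ochre, green, blue, amber and red differ in the spacing of their portions and nothing else, the question is what a later start still costs at that moment.

| flask | substrate | reagent | remark | time |
|---|---|---|---|---|
| Monday's | 0.010 M (in portions, 4) | 0.65 equiv | run made earlier; portions every 0.20 s |  |
| Friday's | 0.010 M (in portions, 4) | 2.6 equiv | run made earlier; portions every 0.20 s |  |
| Sunday's | 0.015 M (in portions, 4) | 1.3 equiv | run made earlier; portions every 0.20 s |  |
| ochre | 0.010 M (in portions, 4) | 1.30 equiv | the portions of substrate follow each other after 0.20 s, the first at the start | 2.5 min |
| green | 0.010 M (in portions, 4) | 1.30 equiv | the portions of substrate follow each other after 0.40 s, the first at the start | 2.5 min |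
| blue | 0.010 M (in portions, 4) | 1.30 equiv | the portions of substrate follow each other after 0.80 s, the first at the start | 2.5 min |
| amber | 0.010 M (in portions, 4) | 1.30 equiv | the portions of substrate follow each other after 1.5 s, the first at the start | 2.5 min |
| red | 0.010 M (in portions, 4) | 1.30 equiv | the portions of substrate follow each other after 3.0 s, the first at the start | 2.5 min |

| run | time / s | target / % |
|---|---|---|
| Monday's | 10.0 | 2.2 |
| Monday's | 20.0 | 5.0 |
| Monday's | 50.0 | 12.1 |
| Monday's | 120 | 20.3 |
| Friday's | 15.0 | 16.1 |
| Friday's | 40.0 | 30.5 |
| Friday's | 80.0 | 36.5 |
| Friday's | 120 | 36.4 |
| Sunday's | 15.0 | 10.2 |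
| Sunday's | 40.0 | 22.1 |
| Sunday's | 80.0 | 30.1 |
| Sunday's | 120 | 34.4 |

(readings scatter by 1 percentage point)

- amount of target at the end, in percent of the substrate charged for ochre, green, blue, amber, red, in this order
- how the row runs (falls, then rises / rises, then falls / hardly changes / rises all the way / falls all the way)

- what was read earlier has a scatter of 1 percentage point, one standard deviation
- steps under discussion: substrate <-> intermediate A; reagent + intermediate A -> target; substrate -> intermediate B; intermediate B -> side product; intermediate B <-> intermediate C; target <-> isomer of the product
- "hardly changes" means that all values lie within two and a half points (for a concentration: within two and a half percent of the largest)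

How late is the widest dosing? The mean delay of a portion is the number of gaps times the interval, divided by two: 0.300 s in ochre and 4.50 s in red, whose interval is the longest, and that is still 3.00% of the time of reading.

Does spreading the substrate change its selectivity? Sunday's flask held 1.50 times the substrate concentration of Monday's and 3.00 times the reagent concentration, and its early gain, as a fraction of the charge per second, read at 15.0 s against Monday's at 20.0 s, came to 2.72 times Monday's. That ratio, a reading with its scatter, stands nearer the reagent's than the substrate's, so I expect thinner substrate to leave the shares as they are.

What, then, does the delay cost? I treat a later flask as the same curve moved to the right, so that it lacks at reading its late gain per second times the extra delay. Sunday's readings from 80.0 s to 120 s give a late gain of 0.00107 s⁻¹ of the charge, and I call that late gain the delay price. By this reckoning red's extra 4.20 s over ochre costs about 0.45 percentage points, less than the scatter, and the gain in Sunday's flask is still slowing.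

The forecast gives 30%, 30%, 30%, 29.9%, 29.7%, so hardly changes, holding that “Dosing therefore should barely change selectivity”. Its drop from ochre to red, 0.3 points, is smaller than my 0.45 points, but the shape is the same, and I take its level.

    substrate ⇌ intermediate A (K = 2.81, k = 0.0725 s⁻¹)
    reagent + intermediate A → target (k = 1.93 L mol⁻¹ s⁻¹)
    substrate → intermediate B (k = 0.0429 s⁻¹)
    intermediate B → side product (k = 0.139 s⁻¹)
    intermediate B ⇌ intermediate C (K = 1.07, k = 0.219 s⁻¹)
    target ⇌ isomer of the product (K = 0.370, k = 0.0494 s⁻¹)

The flasks give 30.4%, 30.4%, 30.4%, 30.4%, 30.3%, so hardly changes. The gradual adding changes red's target by at most 0.1 points, while red ends with 0.535% of substrate left against 0.485% in ochre. On amber the delay price 0.00107 s⁻¹ times the extra 1.95 s gives 0.21 points, and amber stands at 30.4% beside ochre's 30.4%, with a local order in the interval of −0.0016.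

The numbers in the tables were computed with made-up constants.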